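**Retrosynthetic overview**
1. Target 7 ⇒ enol 5 + 3-hydroxy-3-methylbutanoic acid 6, by disconnecting the enol ester C–O bond (last step).
2. Enol 5 ⇒ 4-O-prenyl ether 3 by a retro-Claisen [3,3] shift, which puts the 1,1-dimethylallyl group on C3.
3. Ether 3 ⇒ 4-hydroxy-6-phenyl-2-pyranone 1 + prenol 2 (O-alkylation).
4. Rings: none is formed in the route; the 2-pyranone and the phenyl ring are bought intact in 1.

Assumption: the target has no stereocentre (it is achiral), so no enantiocontrol is needed; 1, 2 and 6 are taken as catalogue chemicals.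

**Step 1**
Reactants: 1 4-hydroxy-6-phenyl-2H-pyran-2-one; 2 3-methylbut-2-en-1-ol (prenol)
Product: 3 4-[(3-methylbut-2-en-1-yl)oxy]-6-phenyl-2H-pyran-2-one
Conditions: PPh3 (1.3 equiv), DIAD (1.3 equiv), THF, 0 °C → rt
Reagents that add atoms: none
Why: Mitsunobu etherification, in which the acidic 4-OH (pKa ≈ 5) is alkylated on O4 by the activated primary allylic alcohol in an SN2 sense without allylic transposition; no stereocentre is formed.

**Step 2**
Reactants: 3 4-[(3-methylbut-2-en-1-yl)oxy]-6-phenyl-2H-pyran-2-one
Product: 5 4-hydroxy-3-(2-methylbut-3-en-2-yl)-6-phenyl-2H-pyran-2-one, via diketo tautomer 4 (not isolated)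
Conditions: degassed PhMe (0.05 M), 110 °C, sealed tube, stopped at full conversion
Reagents that add atoms: none
Why: Claisen rearrangement of the allyl vinyl ether unit C3=C4–O–CH2–CH=CMe2, whose [3,3] shift joins C3 to the CMe2 terminus (the only position available) and gives the C3-quaternary dione, which enolises to the 4-hydroxy-2-pyranone; the transient C3 centre is racemic and is erased on enolisation.

**Step 3**
Reactants: 5 4-hydroxy-3-(2-methylbut-3-en-2-yl)-6-phenyl-2H-pyran-2-one; 6 3-hydroxy-3-methylbutanoic acid (1.5 equiv)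
Product: 7 3-(2-methylbut-3-en-2-yl)-2-oxo-6-phenyl-2H-pyran-4-yl 3-hydroxy-3-methylbutanoate (target)
Conditions: DCC (1.5 equiv), CH2Cl2, 0 °C → rt, no DMAP; filter, neutral work-up
Reagents that add atoms: none
Why: Carbodiimide esterification of the active-ester type, in which the acidic enol behaves like p-nitrophenol toward the O-acylisourea, the blocked C3 rules out an O→C acyl shift, the tertiary alcohol of 6 is too hindered to compete, and leaving out DMAP avoids acyl-pyridinium-mediated β-lactonisation of the product; no stereocentre is formed.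

**Compound list**
1 | 4-hydroxy-6-phenyl-2H-pyran-2-one | O=c1cc(O)cc(-c2ccccc2)o1 | starting material
2 | 3-methylbut-2-en-1-ol (prenol) | CC(C)=CCO | starting material
3 | 4-[(3-methylbut-2-en-1-yl)oxy]-6-phenyl-2H-pyran-2-one | CC(C)=CCOc1cc(-c2ccccc2)oc(=O)c1 | intermediate
4 | 3-(2-methylbut-3-en-2-yl)-6-phenyl-2H-pyran-2,4(3H)-dione (diketo tautomer of 5; racemic at C3, transient) | C=CC(C)(C)C1C(=O)C=C(c2ccccc2)OC1=O | intermediate
5 | 4-hydroxy-3-(2-methylbut-3-en-2-yl)-6-phenyl-2H-pyran-2-one | C=CC(C)(C)c1c(O)cc(-c2ccccc2)oc1=O | intermediate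
6 | 3-hydroxy-3-methylbutanoic acid | CC(C)(O)CC(=O)O | starting material
7 | 3-(2-methylbut-3-en-2-yl)-2-oxo-6-phenyl-2H-pyran-4-yl 3-hydroxy-3-methylbutanoate (achiral) | C=CC(C)(C)c1c(OC(=O)CC(C)(C)O)cc(-c2ccccc2)oc1=O | target

**Step count and risks**
Total step count: 3. Longest linear sequence: 3 steps (1 → 3 → 5 → 7).

With only three steps, all three are the ones most likely to fail.

Step 1 is at risk because the pyranone anion is ambident: C3- or O2-alkylation, or SN2′ scrambling of the prenyl unit, could erode the yield of 3. The fallback sets out from 1 and comes back at 3, and it inverts the roles of the partners. Compound 1 is heated with P2O5 and Bu4NBr in toluene at 100 °C to give 4-bromo-6-phenyl-2H-pyran-2-one F1. The bromide is then displaced at C4 by prenol 2 with Cs2CO3 in MeCN at rt (addition–elimination on the vinylogous acyl bromide) to give 3. The pyranone is now the electrophile and the only nucleophile is the alcohol oxygen, so C-alkylation and allylic transposition cannot occur.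

Step 2 is at risk because the free enol 5, once formed at 110 °C, may add across its own vinyl group to give a dihydrofuro[3,2-c]pyranone, or rearrange further. The fallback sets out from 3 and comes back at 5, and it replaces the free-enol thermolysis by a rearrangement with in-flask trapping. Compound 3 is heated in acetic anhydride with NaOAc at 120 °C, so that 4 and 5 are acetylated as they form. This gives 3-(2-methylbut-3-en-2-yl)-2-oxo-6-phenyl-2H-pyran-4-yl acetate F2, which cannot cyclise. The very reactive enol acetate is then cleaved with pyrrolidine (1.05 equiv, CH2Cl2, 0 °C) followed by a mild acid wash, returning 5.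

Step 3 is at risk because the hindered enol may be acylated more slowly than the activated β-hydroxy acid lactonises, oligomerises or collapses to the N-acylurea. The fallback sets out from 6 (with 5 as coupling partner) and comes back at 7, and it switches to a protected acyl donor in three operations:
- Acid 6 is treated with TESOTf (2.3 equiv) and 2,6-lutidine in CH2Cl2 at 0 °C to give triethylsilyl 3-methyl-3-[(triethylsilyl)oxy]butanoate F3. The silyl ester of F3 is hydrolysed in the same flask with H2O/THF to give 3-methyl-3-[(triethylsilyl)oxy]butanoic acid F4.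
- F4 is coupled with 5 (DCC, cat. DMAP, CH2Cl2; DMAP is safe once the hydroxyl is capped) to give 3-(2-methylbut-3-en-2-yl)-2-oxo-6-phenyl-2H-pyran-4-yl 3-methyl-3-[(triethylsilyl)oxy]butanoate F5.
- The tertiary silyl ether of F5 is removed with HF·pyridine in THF/pyridine at 0 °C, with a quench into pH 7 buffer, to give 7.

**Further compounds**
F1 | step 1 | 4-bromo-6-phenyl-2H-pyran-2-one | O=c1cc(Br)cc(-c2ccccc2)o1
F2 | step 2 | 3-(2-methylbut-3-en-2-yl)-2-oxo-6-phenyl-2H-pyran-4-yl acetate | C=CC(C)(C)c1c(OC(C)=O)cc(-c2ccccc2)oc1=O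
F3 | step 3 | triethylsilyl 3-methyl-3-[(triethylsilyl)oxy]butanoate | CC[Si](CC)(CC)OC(C)(C)CC(=O)O[Si](CC)(CC)CC
F4 | step 3 | 3-methyl-3-[(triethylsilyl)oxy]butanoic acid | CC[Si](CC)(CC)OC(C)(C)CC(=O)O
F5 | step 3 | 3-(2-methylbut-3-en-2-yl)-2-oxo-6-phenyl-2H-pyran-4-yl 3-methyl-3-[(triethylsilyl)oxy]butanoate | C=CC(C)(C)c1c(OC(=O)CC(C)(C)O[Si](CC)(CC)CC)cc(-c2ccccc2)oc1=O
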